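Compound numbers 1–26 are fixed by the steps below and used throughout. Locants C1–C20 are those of the abietane skeleton. Ring B is C5–C10 with the ketone at C7, and ring C is C8, C9, C11–C14. The open ring A leaves C1–C3 as the arm on C10 and C4 as the isopropenyl carbon on C5. In every ring-B compound H-5 is α and the C20 methyl on C10 is β, so the C5 substituent is cis to the methyl and trans to the C1–C3 arm, as in 26.

## Analysis of the target

Compound 26 is a 3,4-seco-abietane. Ring B is a cyclohexenone (C7 ketone) fused through C8=C9 to ring C, a 2-hydroxy-1,4-benzoquinone with carbonyls at C11 and C14, the hydroxyl at C12 and isopropyl at C13. Ring A is open, so C10 carries the C20 methyl and a CH2CH2CO2Me arm (C1–C3), and C5 carries an isopropenyl group. The only stereocentres are the adjacent tertiary C5 and quaternary C10, both S, with the isopropenyl group cis to the methyl and trans to the arm. Sensitive groups are the acidic, redox-active hydroxyquinone, the isopropenyl group (acid, electrophiles, hydrogenation catalysts), the methyl ester, and the C6 methylene, which is enolisable toward a C7 ketone conjugated with a quinone. The synthesis is hard for three reasons: ring C is fully substituted and the C12 oxygen and C13 isopropyl must be placed without ambiguity; three carbonyls (C7, C14, C11) crowd the C8–C9 edge; and C9 is flanked by the quaternary C10. The strategy rests on the C11–C14 run of ring C, which carries oxygen, oxygen, carbon, oxygen and so has the carbon and oxidation pattern of a squaric acid ester, together with the ring-B bond C8=C9, whose C8 is the α-carbon of the C7 enone and can therefore be turned into a nucleophile.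

## Retrosynthetic reasoning

Endgame (26 back to 22). The free C12 hydroxyl is released last from isopropyl ether 25, because a free hydroxyquinone would be O-methylated when the acid 24 is esterified. Acid 24 comes from the primary alcohol of 23 in the same oxidation that turns the hydroquinone into the quinone. Compound 23 is the fully unmasked form of 22. The dioxolane on C7 is removed at the hydroquinone stage, not at the quinone stage: next to an electron-rich arene with an ortho oxygen the ketal ionises easily, whereas next to a quinone the oxocarbenium ion would be destabilised. No C–C bond is cut in this stretch.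

Ring C (22 back to 19). The C9–C11 bond is cut and ring C is unrolled to the four-membered ring of cyclobutenone 19, in which C11 and C14 are still bonded directly to each other and C14 is a carbinol carbon bound to C8. The cut is made here because it removes the whole hexasubstituted ring in one step and leaves a precursor whose four carbons come with O12 and the C13 isopropyl already in place. The forward reaction must open the four-membered ring to a dienylketene (20) with the alkenyl group turned inward, bond the ketene carbon to C9 (21) and aromatise. The carbinol oxygen is kept as a trimethylsilyl ether: it is needed anyway for the preceding step, and it prevents a free hydroxyl from adding to the ketene if closure at the hindered C9 is slow.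

Regiochemistry of the four-carbon unit (19 back to 16 and 17, 16 back to 12 and 13). The C13–isopropyl bond and the C8–C14 bond are cut. Adding an alkenyl nucleophile to a preformed isopropyl-substituted squarate derivative would place the carbinol next to the alkoxy carbon, which is the wrong isomer. The order is therefore reversed: the ring-B alkenyllithium 14 adds first to symmetrical 13, the carbinol is silylated (16), isopropyllithium 17 adds second, and an acid-triggered carbonyl shift with loss of one isopropoxy group gives 19 with the isopropyl carbon next to the carbinol. The alkenyllithium comes from iodide 12. An α-iodoenone ketal is used because it is the standard α-keto vinyl anion equivalent and already carries the C7 oxygen.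

Isopropenyl group and arm (12 back to 8). The two methyl–C4 bonds are cut: the isopropenyl group is traced to the C5 ethyl ester of 10 through tertiary carbinol 11. The silyl ether arm of 10 is traced through alcohol 9 to the methyl ester of 8. The arm has to be a silyl ether and not an ester during the organolithium steps, and the ester on C5 has to stay until the arm ester has been reduced, so the two esters are distinguished by their steric environment.

Iodide, ketal and arm carbons (8 back to 4). Saturation of the arm alkene (7 to 8) is placed after iodination and ketalisation (5 to 6 to 7), because only then is the ring alkene trisubstituted and unreactive toward a metal-free hydrogen transfer. The C1=C2 bond is cut by an ylide olefination of the aldehyde of 4, which adds C2 and C3.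

Ring B (4 back to 1 and 2). C9–C10 and C5–C6 are cut in a cycloaddition between aminosiloxydiene 1 and enal ester 2. This sets both stereocentres at once, fixes their relative configuration through the E geometry of 2, and delivers the C7 ketone and the C8=C9 bond exactly where the later chemistry needs them.

## Alternatives that were turned down

Alternative 1: The ring-B ketone A1 (2-allyl-2-methyl-3-(prop-1-en-2-yl)cyclohexan-1-one, allyl trans to isopropenyl) is disconnected at C4–C5 and C1–C10, which leads back to the enone A2 (2-methylcyclohex-2-en-1-one).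
- Forward key step: an isopropenyl group is transferred from magnesium to the β-carbon of A2 under CuBr·SMe2/chiral diphosphine catalysis, and the magnesium enolate is allylated in the same flask, anti to the new substituent, to give A1.
- In its favour: both stereocentres and both carbon substituents arrive in one operation from the cheap enone A2. The allyl group already has the three carbons of the arm and tolerates organolithium reagents without protection. No ester has to be turned into an isopropenyl group. On front-end step economy it is clearly stronger than the chosen route, which needs nine steps to reach 12.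
- Against it: the carbonyl of A1 sits at C9, C8 is a plain methylene and C7 has no oxygen. Ring C would have to be annulated onto a ketone next to the quaternary centre, and C7 would have to be oxidised late, beside a hydroxyquinone. Conjugate addition to the 2-substituted (trisubstituted) enone A2 and C-allylation of the resulting hindered enolate are each less dependable than on the unsubstituted system. Two terminal alkenes would later have to be told apart.
- In comparison: the chosen strategy offers the C7 oxygen and a C8 nucleophile from the first step, and ring C with all four substituents in a single ring closure.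

Alternative 2: Ring B is disconnected at C9–C10 and C5–C6.
- Forward key step: the chromium-catalysed cycloaddition of the same diene and dienophile that open the chosen route (1 and 2), giving A3 (ethyl 2-formyl-2-methyl-5-oxocyclohex-3-ene-1-carboxylate, formyl trans to ester, identical with 4).
- In its favour: it is catalytic, sets both stereocentres in one step, guarantees the relative configuration through the alkene geometry, and puts the C7 ketone and C8=C9 alkene in the right place. On ring B it is as strong as anything available, which is why it is used as step 1 here.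
- Against it: as a strategy in its own right it solves the easier half of the molecule. The hexasubstituted hydroxyquinone would be left to a stepwise annulation and oxygenation sequence on the C8–C9 edge of A3, where three oxygens and the isopropyl group would have to be placed one substituent at a time.
- In comparison: the chosen strategy keeps this cycloaddition as a supplier and puts the strategic weight, and the risk, on the one step that builds ring C complete.

Alternative 3: Ring C is disconnected at C11–C12, C13–C14 and C8–C14.
- Forward key step: the carbene complex A4 (the pentacarbonyl alkenyl(methoxy)carbene complex of zerovalent chromium whose carbene carbon C11 is bonded to C9 of ring B), the alkyne A5 (3-methylbut-1-yne) and one carbonyl ligand combine in a Dötz benzannulation. The product is the 4-methoxyphenol A6 (C14 hydroxyl, C13 isopropyl, C11 methoxy, C12 unsubstituted, C7 a methylene).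
- In its favour: three components converge, insertion of A5 places the isopropyl group next to the new hydroxyl reliably, and the ring closes at C8, away from the quaternary C10. On that last point it is stronger than the chosen route, whose closure is at the hindered C9.
- Against it: A6 lacks the C12 oxygen and the C7 oxygen, so two late C–H oxidations are needed, one on a quinone and one benzylic. The carbene carbon of A4 has to be installed on the carbon next to C10. Hindered carbene complexes often divert to cyclobutenones, indenes or furans, and chromium is used stoichiometrically.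
- In comparison: the chosen strategy accepts the harder closure and gets in return a ring C that arrives with O11, O12, the isopropyl group and O14 in place and a ring B that already carries O7.

Key step: step 12

Assumption (remark on the chemistry): the chromium complex is taken to shield one face of bound 2; the enantiomer of the complex that leads to (1R,2R)-4 is meant.

## Steps

Step 1
Reactants: 1 (E)-1-(dimethylamino)-3-(tert-butyldimethylsilyloxy)buta-1,3-diene; 2 ethyl (E)-3-methyl-4-oxobut-2-enoate
Product: 4 ethyl (1R,2R)-2-formyl-2-methyl-5-oxocyclohex-3-ene-1-carboxylate, via cycloadduct 3 (not isolated)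
Conditions: the appropriate enantiomer of (salen)CrSbF6 (trivalent chromium; salen = N,N'-bis(3,5-di-tert-butylsalicylidene)-trans-cyclohexane-1,2-diaminate; 5 mol %), 4 Å MS, CH2Cl2, −40 °C; then 1 M HCl, THF, 0 °C
Reagents that add atoms: none
Why: Catalytic asymmetric Diels–Alder reaction in which the chromium centre binds the aldehyde of 2, so the nucleophilic CH2 terminus of 1 bonds to the ester-bearing carbon (C5–C6) and the amino-bearing terminus to the methyl-bearing carbon (C9–C10). Suprafacial addition carries the E geometry of 2 into the cis relation of ester and methyl, and the ligand-shielded face sets C5 and C10 together. Acid then hydrolyses the silyl enol ether and expels dimethylamine to leave the enone.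

Step 2
Reactants: 4 ethyl (1R,2R)-2-formyl-2-methyl-5-oxocyclohex-3-ene-1-carboxylate
Product: 5 ethyl 2-[(E)-3-methoxy-3-oxoprop-1-enyl]-2-methyl-5-oxocyclohex-3-ene-1-carboxylate (ring stereocentres as in 4)
Conditions: Ph3P=CHCO2Me, toluene, 60 °C
Reagents that add atoms: methyl (triphenylphosphoranylidene)acetate, COC(=O)C=P(c1ccccc1)(c1ccccc1)c1ccccc1
Why: Wittig olefination with a stabilised ylide, which reacts only with the aldehyde and leaves the enone and the ester alone, adds C2 and C3 of the arm. The neutral conditions avoid base-induced loss of the formyl group and epimerisation at C5. The alkene geometry is of no consequence because the bond is saturated in step 5.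

Step 3
Reactants: 5 ethyl 2-[(E)-3-methoxy-3-oxoprop-1-enyl]-2-methyl-5-oxocyclohex-3-ene-1-carboxylate
Product: 6 ethyl 4-iodo-2-[(E)-3-methoxy-3-oxoprop-1-enyl]-2-methyl-5-oxocyclohex-3-ene-1-carboxylate (iodine on C8)
Conditions: I2, pyridine, CH2Cl2, 0 °C → rt
Reagents that add atoms: iodine, II
Why: α-Iodination of a cyclic enone by conjugate addition of pyridine, iodination of the enolate at C8 and elimination, a reaction that is standard for 4,4-disubstituted cyclohex-2-enones. The acrylate arm is a weaker acceptor with a neopentyl β-carbon and should not enter this cycle.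

Step 4
Reactants: 6 ethyl 4-iodo-2-[(E)-3-methoxy-3-oxoprop-1-enyl]-2-methyl-5-oxocyclohex-3-ene-1-carboxylate
Product: 7 ethyl 6-iodo-8-[(E)-3-methoxy-3-oxoprop-1-enyl]-8-methyl-1,4-dioxaspiro[4.5]dec-6-ene-9-carboxylate
Conditions: HOCH2CH2OH, TsOH·H2O (cat.), benzene, reflux, azeotropic removal of water
Reagents that add atoms: ethane-1,2-diol, OCCO
Why: Acid-catalysed ketalisation of the C7 ketone, and the double bond cannot move out of position because C10 is quaternary. The ketal protects C7 through all organometallic steps and makes the iodoalkene a precursor of an α-keto vinyl anion equivalent.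

Step 5
Reactants: 7 ethyl 6-iodo-8-[(E)-3-methoxy-3-oxoprop-1-enyl]-8-methyl-1,4-dioxaspiro[4.5]dec-6-ene-9-carboxylate
Product: 8 ethyl 6-iodo-8-(3-methoxy-3-oxopropyl)-8-methyl-1,4-dioxaspiro[4.5]dec-6-ene-9-carboxylate
Conditions: 2-O2NC6H4SO2NHNH2, Et3N, CH2Cl2, rt
Reagents that add atoms: none
Why: Diimide reduction: the diimide released from the sulfonyl hydrazide transfers two hydrogens to the disubstituted arm alkene, while the trisubstituted iodoalkene reacts far more slowly and its C–I bond, which a hydrogenation catalyst would cleave, is not touched. The step is placed after ketalisation so that the hydrazide finds no ketone to condense with.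

Step 6
Reactants: 8 ethyl 6-iodo-8-(3-methoxy-3-oxopropyl)-8-methyl-1,4-dioxaspiro[4.5]dec-6-ene-9-carboxylate
Product: 9 ethyl 8-(3-hydroxypropyl)-6-iodo-8-methyl-1,4-dioxaspiro[4.5]dec-6-ene-9-carboxylate
Conditions: LiBH4, THF, 0 °C → rt
Reagents that add atoms: none
Why: Chemoselective ester reduction: the unhindered methyl ester on the primary chain should be reduced well before the ethyl ester on C5, which sits on a secondary carbon next to the quaternary C10. Ketal and iodoalkene are inert to borohydride.

Step 7
Reactants: 9 ethyl 8-(3-hydroxypropyl)-6-iodo-8-methyl-1,4-dioxaspiro[4.5]dec-6-ene-9-carboxylate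
Product: 10 ethyl 8-[3-(tert-butyldimethylsilyloxy)propyl]-6-iodo-8-methyl-1,4-dioxaspiro[4.5]dec-6-ene-9-carboxylate
Conditions: TBSCl, imidazole, DMF, rt
Reagents that add atoms: tert-butyldimethylsilyl chloride, CC(C)(C)[Si](C)(C)Cl
Why: Routine silylation of a primary alcohol. The silyl ether withstands the organolithium reagents and the thermolysis and is removed by aqueous acid in step 13.

Step 8
Reactants: 10 ethyl 8-[3-(tert-butyldimethylsilyloxy)propyl]-6-iodo-8-methyl-1,4-dioxaspiro[4.5]dec-6-ene-9-carboxylate
Product: 11 2-{8-[3-(tert-butyldimethylsilyloxy)propyl]-6-iodo-8-methyl-1,4-dioxaspiro[4.5]dec-6-en-9-yl}propan-2-ol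
Conditions: MeLi, CeCl3, THF, −78 → 0 °C
Reagents that add atoms: methyllithium, [Li]C
Why: Double addition of a methylcerium reagent to the ester gives the tertiary carbinol. The organocerium species is non-basic, so the intermediate methyl ketone is not enolised and C5 keeps its configuration, and it does not exchange with the alkenyl iodide.

Step 9
Reactants: 11 2-{8-[3-(tert-butyldimethylsilyloxy)propyl]-6-iodo-8-methyl-1,4-dioxaspiro[4.5]dec-6-en-9-yl}propan-2-ol
Product: 12 tert-butyl{3-[6-iodo-8-methyl-9-(prop-1-en-2-yl)-1,4-dioxaspiro[4.5]dec-6-en-8-yl]propoxy}dimethylsilane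
Conditions: SOCl2, pyridine, CH2Cl2, −20 → 0 °C
Reagents that add atoms: none
Why: Dehydration of the tertiary alcohol through its chlorosulfite by base-induced elimination. The six methyl hydrogens are exposed whereas H-5 is shielded by the quaternary C10, and the tetrasubstituted isopropylidene isomer would suffer allylic strain against the C10 substituents, so the isopropenyl isomer should prevail. Pyridine buffers the medium for the dioxolane and the silyl ether.

Step 10
Reactants: 12 tert-butyl{3-[6-iodo-8-methyl-9-(prop-1-en-2-yl)-1,4-dioxaspiro[4.5]dec-6-en-8-yl]propoxy}dimethylsilane; 13 diisopropyl squarate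
Product: 16 4-(ring-B alkenyl)-2,3-diisopropoxy-4-(trimethylsilyloxy)cyclobut-2-en-1-one (ring-B alkenyl = 12 with the four-membered ring on C8 in place of iodine; both carbinol epimers), via alkenyllithium 14 (not isolated), via lithium alkoxide 15 (not isolated)
Conditions: t-BuLi (2 equiv), THF, −78 °C; then 13, −78 °C; then TMSCl, −78 → 0 °C
Reagents that add atoms: chlorotrimethylsilane, C[Si](C)(C)Cl
Why: Iodine–lithium exchange gives the alkenyllithium, which is stable because β-elimination of a ketal oxygen would require a cyclic allene. 1,2-Addition to one of the two equivalent carbonyls of the squarate forms the C8–C14 bond, and the tertiary alkoxide is capped in the flask so that this oxygen cannot ionise in step 11. The carbinol configuration is irrelevant because C14 becomes sp2 in step 12.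

Step 11
Reactants: 16 4-(ring-B alkenyl)-2,3-diisopropoxy-4-(trimethylsilyloxy)cyclobut-2-en-1-one; 17 isopropyllithium
Product: 19 4-(ring-B alkenyl)-2-isopropoxy-3-isopropyl-4-(trimethylsilyloxy)cyclobut-2-en-1-one, via lithium alkoxide 18 (not isolated)
Conditions: 17, THF, −78 °C; then (CF3CO)2O, −78 °C; then aq. NaHCO3
Reagents that add atoms: water, O
Why: Addition of the alkyllithium to the remaining carbonyl followed by trifluoroacetylation of the alkoxide triggers ionisation to an isopropoxy-stabilised cyclobutenyl cation, and hydrolysis moves the carbonyl to the far carbon with loss of one isopropoxy group (1,3-carbonyl transposition of squarate bis-adducts). This places the isopropyl carbon (C13) next to the carbinol carbon (C14). If the bulky nucleophile instead adds in conjugate fashion and expels isopropoxide, the same constitution results, so the regiochemistry does not depend on the mode of attack.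

Step 12
Reactants: 19 4-(ring-B alkenyl)-2-isopropoxy-3-isopropyl-4-(trimethylsilyloxy)cyclobut-2-en-1-one
Product: 22 ring-C hydroquinone with 11-hydroxyl, 12-isopropoxy, 13-isopropyl, 14-trimethylsilyloxy, C7 dioxolane and C3 tert-butyldimethylsilyl ether, via dienylketene 20 (not isolated), via cyclohexadienone 21 (not isolated)
Conditions: p-xylene (degassed), 138 °C, Ar
Reagents that add atoms: none
Why: Heating opens the C11–C14 bond of the cyclobutenone in a conrotatory 4π electrocyclic reaction; the silyloxy donor on C14 rotates outward, which turns the ring-B alkenyl group inward, cis to the ketene arm of 20. The ketene carbon C11 then bonds to C9 in a disrotatory 6π electrocyclisation of the C11=C12–C13=C14–C8=C9 system, closing ring C as the cyclohexadienone 21, and transfer of the C9 hydrogen to O11 aromatises it to 22. The closest known reaction type is the Moore ring expansion of squarate-derived 4-alkenyl-4-hydroxy- or 4-silyloxycyclobutenones to hydroquinones, here with a hindered cycloalkenyl group. No stereocentre is formed: both C14 epimers of 19 give the same ketene, C9 is stereogenic only in 21, and C5 and C10 are not touched under neutral thermal conditions. The step needs two selectivities: the regiochemistry (isopropoxy on C12, isopropyl on C13) is fixed in 19 by the order of addition in steps 10 and 11, and the torquoselectivity is inherent to an oxygen donor on the breaking bond. Keeping the carbinol as a silyl ether blocks addition of a hydroxyl to the ketene, which matters because bond formation at C9, beside the quaternary C10, is expected to be slow. Release of four-membered ring strain and aromatisation drive the closure. Any silyl migration between O14 and O11 is without consequence, since step 13 removes the group.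

Step 13
Reactants: 22 ring-C hydroquinone with 11-hydroxyl, 12-isopropoxy, 13-isopropyl, 14-trimethylsilyloxy, C7 dioxolane and C3 tert-butyldimethylsilyl ether
Product: 23 11,14-dihydroxy-12-isopropoxy-13-isopropyl arene with C7 ketone and 3-hydroxypropyl arm on C10
Conditions: 1 M HCl (aq.), THF, rt, Ar
Reagents that add atoms: water, O
Why: Acid hydrolysis: the C7 dioxolane is now benzylic and ortho to a phenolic oxygen, so it ionises readily, which is why C7 is unmasked before the ring is oxidised to the electron-poor quinone. The aryl trimethylsilyl ether and the primary silyl ether fall under the same conditions, while the aryl isopropyl ether, the isopropenyl group and both stereocentres are unaffected.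

Step 14
Reactants: 23 11,14-dihydroxy-12-isopropoxy-13-isopropyl arene with C7 ketone and 3-hydroxypropyl arm on C10
Product: 24 3-[12-isopropoxy-13-isopropyl-7,11,14-trioxo ring-B/C quinone]propanoic acid (C3 acid)
Conditions: PhI(OAc)2, TEMPO (cat.), MeCN/H2O, rt
Reagents that add atoms: water, O
Why: One oxidant does two jobs: PhI(OAc)2 oxidises the hydroquinone to the quinone, and the nitroxyl-catalysed oxidation in aqueous acetonitrile takes the primary alcohol through the aldehyde hydrate to the carboxylic acid. The near-neutral medium spares the isopropenyl group, the vinylogous isopropyl ester at C12 and the enolisable C6 methylene.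

Step 15
Reactants: 24 3-[12-isopropoxy-13-isopropyl-7,11,14-trioxo ring-B/C quinone]propanoic acid
Product: 25 methyl ester of 24 (12-isopropyl ether of 26)
Conditions: TMSCHN2, toluene/MeOH, 0 °C
Reagents that add atoms: trimethylsilyldiazomethane, C[Si](C)(C)C=[N+]=[N-]
Why: Methyl esterification of a carboxylic acid under neutral conditions. The C12 oxygen is still an isopropyl ether, so the acidic hydroxyquinone that would also be methylated is not yet present, and the fully substituted quinone offers no open C=C for dipolar addition.

Step 16
Reactants: 25 methyl ester of 24 (12-isopropyl ether of 26)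
Product: 26 methyl 3-[(1S,2S)-7-hydroxy-1-methyl-4,5,8-trioxo-6-(propan-2-yl)-2-(prop-1-en-2-yl)-1,2,3,4,5,8-hexahydronaphthalen-1-yl]propanoate
Conditions: BCl3, CH2Cl2, −78 °C; then H2O
Reagents that add atoms: none
Why: Lewis acid dealkylation: BCl3 is held between the C11 carbonyl and the C12 ether oxygen and cleaves the secondary isopropyl group as the chloride, a vinylogous ester cleavage. At −78 °C with short contact the methyl ester and the isopropenyl group should survive, and hydrolysis of the borate gives the hydroxyquinone.

## Compound list

1 | (E)-1-(dimethylamino)-3-(tert-butyldimethylsilyloxy)buta-1,3-diene | CN(C)/C=C/C(=C)O[Si](C)(C)C(C)(C)C | starting material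
2 | ethyl (E)-3-methyl-4-oxobut-2-enoate | CCOC(=O)/C=C(\C)C=O | starting material
3 | ethyl 3-(tert-butyldimethylsilyloxy)-5-(dimethylamino)-6-formyl-6-methylcyclohex-3-ene-1-carboxylate (C1 and C6 as in 4, amino-bearing carbon unassigned; not isolated) | CCOC(=O)[C@@H]1CC(O[Si](C)(C)C(C)(C)C)=CC(N(C)C)[C@@]1(C)C=O | intermediate
4 | ethyl (1R,2R)-2-formyl-2-methyl-5-oxocyclohex-3-ene-1-carboxylate (ester cis to methyl, trans to formyl) | CCOC(=O)[C@@H]1CC(=O)C=C[C@@]1(C)C=O | intermediate
5 | ethyl 2-[(E)-3-methoxy-3-oxoprop-1-enyl]-2-methyl-5-oxocyclohex-3-ene-1-carboxylate (ring stereocentres as in 4) | CCOC(=O)[C@@H]1CC(=O)C=C[C@@]1(C)/C=C/C(=O)OC | intermediate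
6 | ethyl 4-iodo-2-[(E)-3-methoxy-3-oxoprop-1-enyl]-2-methyl-5-oxocyclohex-3-ene-1-carboxylate | CCOC(=O)[C@@H]1CC(=O)C(I)=C[C@@]1(C)/C=C/C(=O)OC | intermediate
7 | ethyl 6-iodo-8-[(E)-3-methoxy-3-oxoprop-1-enyl]-8-methyl-1,4-dioxaspiro[4.5]dec-6-ene-9-carboxylate (ester cis to methyl) | CCOC(=O)[C@@H]1CC2(OCCO2)C(I)=C[C@@]1(C)/C=C/C(=O)OC | intermediate
8 | ethyl 6-iodo-8-(3-methoxy-3-oxopropyl)-8-methyl-1,4-dioxaspiro[4.5]dec-6-ene-9-carboxylate | CCOC(=O)[C@@H]1CC2(OCCO2)C(I)=C[C@@]1(C)CCC(=O)OC | intermediate
9 | ethyl 8-(3-hydroxypropyl)-6-iodo-8-methyl-1,4-dioxaspiro[4.5]dec-6-ene-9-carboxylate | CCOC(=O)[C@@H]1CC2(OCCO2)C(I)=C[C@@]1(C)CCCO | intermediate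
10 | ethyl 8-[3-(tert-butyldimethylsilyloxy)propyl]-6-iodo-8-methyl-1,4-dioxaspiro[4.5]dec-6-ene-9-carboxylate | CCOC(=O)[C@@H]1CC2(OCCO2)C(I)=C[C@@]1(C)CCCO[Si](C)(C)C(C)(C)C | intermediate
11 | 2-{8-[3-(tert-butyldimethylsilyloxy)propyl]-6-iodo-8-methyl-1,4-dioxaspiro[4.5]dec-6-en-9-yl}propan-2-ol | CC(C)(O)[C@@H]1CC2(OCCO2)C(I)=C[C@@]1(C)CCCO[Si](C)(C)C(C)(C)C | intermediate
12 | tert-butyl{3-[6-iodo-8-methyl-9-(prop-1-en-2-yl)-1,4-dioxaspiro[4.5]dec-6-en-8-yl]propoxy}dimethylsilane (5β-isopropenyl, 10β-methyl; iodine on C8, dioxolane on C7) | C=C(C)[C@@H]1CC2(OCCO2)C(I)=C[C@@]1(C)CCCO[Si](C)(C)C(C)(C)C | intermediate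
13 | diisopropyl squarate (3,4-diisopropoxycyclobut-3-ene-1,2-dione) | CC(C)OC1=C(OC(C)C)C(=O)C1=O | starting material
14 | C8 alkenyllithium from 12 (lithium in place of iodine; not isolated) | C=C(C)[C@@H]1CC2(OCCO2)C([Li])=C[C@@]1(C)CCCO[Si](C)(C)C(C)(C)C | intermediate
15 | lithium alkoxide of 4-(ring-B alkenyl)-4-hydroxy-2,3-diisopropoxycyclobut-2-en-1-one (not isolated) | C=C(C)[C@@H]1CC2(OCCO2)C(C3(O[Li])C(OC(C)C)=C(OC(C)C)C3=O)=C[C@@]1(C)CCCO[Si](C)(C)C(C)(C)C | intermediate
16 | 4-(ring-B alkenyl)-2,3-diisopropoxy-4-(trimethylsilyloxy)cyclobut-2-en-1-one (both carbinol epimers) | C=C(C)[C@@H]1CC2(OCCO2)C(C3(O[Si](C)(C)C)C(OC(C)C)=C(OC(C)C)C3=O)=C[C@@]1(C)CCCO[Si](C)(C)C(C)(C)C | intermediate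
17 | isopropyllithium | CC(C)[Li] | starting material
18 | lithium 4-(ring-B alkenyl)-1-isopropyl-2,3-diisopropoxy-4-(trimethylsilyloxy)cyclobut-2-en-1-olate (not isolated) | C=C(C)[C@@H]1CC2(OCCO2)C(C3(O[Si](C)(C)C)C(OC(C)C)=C(OC(C)C)C3(O[Li])C(C)C)=C[C@@]1(C)CCCO[Si](C)(C)C(C)(C)C | intermediate
19 | 4-(ring-B alkenyl)-2-isopropoxy-3-isopropyl-4-(trimethylsilyloxy)cyclobut-2-en-1-one (both carbinol epimers; C7 dioxolane, C3 silyl ether) | C=C(C)[C@@H]1CC2(OCCO2)C(C3(O[Si](C)(C)C)C(C(C)C)=C(OC(C)C)C3=O)=C[C@@]1(C)CCCO[Si](C)(C)C(C)(C)C | intermediate
20 | dienylketene: C11 ketene, C12 isopropoxy, C13 isopropyl, C14 trimethylsilyloxy, ring-B alkenyl on C14 cis to C12 (not isolated) | C=C(C)[C@@H]1CC2(OCCO2)C(/C(O[Si](C)(C)C)=C(C(C)C)\C(OC(C)C)=C=O)=C[C@@]1(C)CCCO[Si](C)(C)C(C)(C)C | intermediate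
21 | ring-C cyclohexa-2,4-dienone with C11 carbonyl and C9 hydrogen (not isolated) | C=C(C)[C@@H]1CC2(OCCO2)C3=C(O[Si](C)(C)C)C(C(C)C)=C(OC(C)C)C(=O)C3[C@@]1(C)CCCO[Si](C)(C)C(C)(C)C | intermediate
22 | ring-C hydroquinone: 11-hydroxyl, 12-isopropoxy, 13-isopropyl, 14-trimethylsilyloxy, C7 dioxolane, C3 tert-butyldimethylsilyl ether | C=C(C)[C@@H]1CC2(OCCO2)c3c(O[Si](C)(C)C)c(C(C)C)c(OC(C)C)c(O)c3[C@@]1(C)CCCO[Si](C)(C)C(C)(C)C | intermediate
23 | 11,14-dihydroxy-12-isopropoxy-13-isopropyl arene with C7 ketone, 5β-isopropenyl, 10β-methyl and 10α-(3-hydroxypropyl) | C=C(C)[C@@H]1CC(=O)c2c(O)c(C(C)C)c(OC(C)C)c(O)c2[C@@]1(C)CCCO | intermediate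
24 | 12-isopropoxy-13-isopropyl-7,11,14-trioxo quinone with C3 carboxylic acid | C=C(C)[C@@H]1CC(=O)C2=C(C(=O)C(OC(C)C)=C(C(C)C)C2=O)[C@@]1(C)CCC(=O)O | intermediate
25 | methyl ester of 24 (12-isopropyl ether of 26) | C=C(C)[C@@H]1CC(=O)C2=C(C(=O)C(OC(C)C)=C(C(C)C)C2=O)[C@@]1(C)CCC(=O)OC | intermediate
26 | methyl 3-[(1S,2S)-7-hydroxy-1-methyl-4,5,8-trioxo-6-(propan-2-yl)-2-(prop-1-en-2-yl)-1,2,3,4,5,8-hexahydronaphthalen-1-yl]propanoate | C=C(C)[C@@H]1CC(=O)C2=C(C(=O)C(O)=C(C(C)C)C2=O)[C@@]1(C)CCC(=O)OC | target

## Step count and least certain steps

Total step count: 16. Longest linear sequence: 16 steps (1 and 2 to 26); 13 and 17 are commercial and enter at steps 10 and 11.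

Step 12 (key step). The most likely failure is that ring opening occurs but closure does not: the spiro-dioxolane on C7 and the quaternary C10 both hinder the C8=C9 bond from becoming coplanar with the ketene diene, so 20 would revert to 19 and slowly be lost to other ketene reactions. The fallback keeps the ring expansion but carries C7 at the alcohol oxidation level, where a secondary silyl ether can turn its hydrogen toward C14. It sets out from 12: mild hydrolysis of the ketal (pyridinium p-toluenesulfonate, wet acetone, 40 °C) gives iodoenone F1, Luche reduction (NaBH4, CeCl3·7H2O, MeOH) gives allylic alcohol F2, and silylation (TBSOTf, 2,6-lutidine) gives bis-silyl ether F3. The operations of steps 10 and 11 then give squarate adduct F4 and transposed cyclobutenone F5, thermolysis gives hydroquinone F6, and fluoride (Bu4NF, THF) removes the three silyl groups to give tetraol F7. The oxidation of step 14, with one more equivalent of PhI(OAc)2, converts the C7 carbinol into the ketone together with quinone and acid formation, and the route is rejoined at 24.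

Step 11. The most likely failure is that the bulky secondary alkyllithium does not add cleanly to a carbonyl flanked by the fully substituted C14 (hydride transfer instead of addition), or that the strained alkoxide 18 fragments before it is acylated. The fallback fixes the regiochemistry on the small partners instead and sets out from 13 and 12. Addition of 17 to 13 followed by aqueous HCl gives 3-isopropoxy-4-isopropylcyclobut-3-ene-1,2-dione F8. Its more electrophilic carbonyl, the one next to the alkoxy carbon, is masked selectively (MeOSiMe3, TMSOTf cat., CH2Cl2, −78 °C) as dimethyl ketal F9. Alkenyllithium 14, made from 12 as in step 10, adds to the remaining carbonyl to give carbinol F10. Dilute aqueous acid cleaves the acyclic ketal, which is far more labile than the C7 dioxolane, to give hydroxycyclobutenone F11, and silylation (TMSCl, imidazole) returns to 19.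

Step 1. The most likely failure is erosion of enantiomeric purity by uncatalysed cycloaddition, because the diene is very reactive and 2 is activated at both alkene carbons. The fallback moves the control element from the catalyst to the diene and sets out from 2. The C2-symmetric aminosiloxydiene F12, made from (2R,5R)-2,5-diphenylpyrrolidine (the antipode of the auxiliary being chosen to lead to 4), adds to 2 without catalyst to give cycloadduct F13. The same acid work-up releases the recoverable auxiliary and the route is rejoined at 4.

Step 9. The most likely failure is competing loss of H-5, which would give the isopropylidene isomer and erase C5, or capture of the tertiary cation by chloride. The fallback builds the alkene by carbonyl olefination instead of elimination. It sets out from 10: MeNH(OMe)·HCl/AlMe3 gives the N-methoxy-N-methylamide F14, MeMgBr gives methyl ketone F15, and methylenation with Ph3P=CH2 (THF, 0 °C) rejoins the route at 12.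

Step 5. The most likely failure is sluggish hydrogen transfer to an alkene that has a neopentyl terminus, with decomposition of diimide outrunning reduction. The fallback is a conjugate hydride reduction that acts only on the enoate: [(Ph3P)CuH]6 (monovalent copper, catalytic) with polymethylhydrosiloxane and t-BuOH in toluene converts 7 directly into 8, and no new compound is involved.

## Further compounds

F1 | step 12 | 4-[3-(tert-butyldimethylsilyloxy)propyl]-2-iodo-4-methyl-5-(prop-1-en-2-yl)cyclohex-2-en-1-one (stereocentres as in 12) | C=C(C)[C@@H]1CC(=O)C(I)=C[C@@]1(C)CCCO[Si](C)(C)C(C)(C)C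
F2 | step 12 | 4-[3-(tert-butyldimethylsilyloxy)propyl]-2-iodo-4-methyl-5-(prop-1-en-2-yl)cyclohex-2-en-1-ol (either C7 epimer) | C=C(C)[C@@H]1CC(O)C(I)=C[C@@]1(C)CCCO[Si](C)(C)C(C)(C)C
F3 | step 12 | tert-butyldimethylsilyl ether of F2 at the C7 oxygen | C=C(C)[C@@H]1CC(O[Si](C)(C)C(C)(C)C)C(I)=C[C@@]1(C)CCCO[Si](C)(C)C(C)(C)C
F4 | step 12 | 4-(ring-B alkenyl)-2,3-diisopropoxy-4-(trimethylsilyloxy)cyclobut-2-en-1-one with C7 silyl ether | C=C(C)[C@@H]1CC(O[Si](C)(C)C(C)(C)C)C(C2(O[Si](C)(C)C)C(OC(C)C)=C(OC(C)C)C2=O)=C[C@@]1(C)CCCO[Si](C)(C)C(C)(C)C
F5 | step 12 | 4-(ring-B alkenyl)-2-isopropoxy-3-isopropyl-4-(trimethylsilyloxy)cyclobut-2-en-1-one with C7 silyl ether | C=C(C)[C@@H]1CC(O[Si](C)(C)C(C)(C)C)C(C2(O[Si](C)(C)C)C(C(C)C)=C(OC(C)C)C2=O)=C[C@@]1(C)CCCO[Si](C)(C)C(C)(C)C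
F6 | step 12 | ring-C hydroquinone with 11-hydroxyl, 12-isopropoxy, 13-isopropyl, 14-trimethylsilyloxy, C7 and C3 tert-butyldimethylsilyl ethers | C=C(C)[C@@H]1CC(O[Si](C)(C)C(C)(C)C)c2c(O[Si](C)(C)C)c(C(C)C)c(OC(C)C)c(O)c2[C@@]1(C)CCCO[Si](C)(C)C(C)(C)C
F7 | step 12 | 7,11,14-trihydroxy-12-isopropoxy-13-isopropyl arene with 3-hydroxypropyl arm on C10 | C=C(C)[C@@H]1CC(O)c2c(O)c(C(C)C)c(OC(C)C)c(O)c2[C@@]1(C)CCCO
F8 | step 11 | 3-isopropoxy-4-isopropylcyclobut-3-ene-1,2-dione | CC(C)OC1=C(C(C)C)C(=O)C1=O
F9 | step 11 | 3-isopropoxy-4,4-dimethoxy-2-isopropylcyclobut-2-en-1-one | COC1(OC)C(OC(C)C)=C(C(C)C)C1=O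
F10 | step 11 | 1-(ring-B alkenyl)-3-isopropoxy-4,4-dimethoxy-2-isopropylcyclobut-2-en-1-ol | C=C(C)[C@@H]1CC2(OCCO2)C(C3(O)C(C(C)C)=C(OC(C)C)C3(OC)OC)=C[C@@]1(C)CCCO[Si](C)(C)C(C)(C)C
F11 | step 11 | 4-(ring-B alkenyl)-4-hydroxy-2-isopropoxy-3-isopropylcyclobut-2-en-1-one | C=C(C)[C@@H]1CC2(OCCO2)C(C3(O)C(C(C)C)=C(OC(C)C)C3=O)=C[C@@]1(C)CCCO[Si](C)(C)C(C)(C)C
F12 | step 1 | (2R,5R)-1-[(E)-3-(tert-butyldimethylsilyloxy)buta-1,3-dienyl]-2,5-diphenylpyrrolidine | C=C(O[Si](C)(C)C(C)(C)C)/C=C/N1[C@@H](c2ccccc2)CC[C@@H]1c1ccccc1
F13 | step 1 | ethyl 3-(tert-butyldimethylsilyloxy)-5-[(2R,5R)-2,5-diphenylpyrrolidin-1-yl]-6-formyl-6-methylcyclohex-3-ene-1-carboxylate (C1 and C6 as in 4) | CCOC(=O)[C@@H]1CC(O[Si](C)(C)C(C)(C)C)=CC(N2[C@@H](c3ccccc3)CC[C@@H]2c2ccccc2)[C@@]1(C)C=O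
F14 | step 9 | 8-[3-(tert-butyldimethylsilyloxy)propyl]-6-iodo-N-methoxy-N,8-dimethyl-1,4-dioxaspiro[4.5]dec-6-ene-9-carboxamide | CON(C)C(=O)[C@@H]1CC2(OCCO2)C(I)=C[C@@]1(C)CCCO[Si](C)(C)C(C)(C)C
F15 | step 9 | 1-{8-[3-(tert-butyldimethylsilyloxy)propyl]-6-iodo-8-methyl-1,4-dioxaspiro[4.5]dec-6-en-9-yl}ethan-1-one | CC(=O)[C@@H]1CC2(OCCO2)C(I)=C[C@@]1(C)CCCO[Si](C)(C)C(C)(C)C
F0 | step 5 | none | none
A1 | alternative 1 | 2-allyl-2-methyl-3-(prop-1-en-2-yl)cyclohexan-1-one (allyl trans to isopropenyl) | C=C(C)[C@@H]1CCCC(=O)[C@@]1(C)CC=C
A2 | alternative 1 | 2-methylcyclohex-2-en-1-one | CC1=CCCCC1=O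
A3 | alternative 2 | ethyl 2-formyl-2-methyl-5-oxocyclohex-3-ene-1-carboxylate (formyl trans to ester) | CCOC(=O)[C@@H]1CC(=O)C=C[C@@]1(C)C=O
A4 | alternative 3 | pentacarbonyl[methoxy(ring-B alkenyl)carbene]chromium, carbene carbon C11 bonded to C9, C10 bearing methyl and allyl, C5 isopropenyl | C=C(C)[C@@H]1CCC=C(C(OC)=[Cr](=C=O)(=C=O)(=C=O)(=C=O)=C=O)[C@@]1(C)CC=C
A5 | alternative 3 | 3-methylbut-1-yne | C#CC(C)C
A6 | alternative 3 | ring-C phenol with C14 hydroxyl, C13 isopropyl, C11 methoxy, unsubstituted C12 | C=C(C)[C@@H]1CCc2c(O)c(C(C)C)cc(OC)c2[C@@]1(C)CC=C
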